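All runs were computed for an exercise; the scatter is artificial.

Early times give us the rate, and the rate is what we follow here.

| flask | substrate | activator | capture agent | temperature | remark | time |
|---|---|---|---|---|---|---|
| Tuesday's | 0.50 M | 0.95 equiv | 0.050 M | 30 °C | run made earlier |  |
| Saturday's | 0.50 M | 0.47 equiv | 0.050 M | 41 °C | run made earlier |  |
| Friday's | 0.50 M | 0.71 equiv | 0.050 M | 30 °C | run made earlier |  |
| Sunday's | 0.50 M | 0.95 equiv | 0.025 M | 41 °C | run made earlier |  |
| green | 0.50 M (fed, over 2.5 h) | 0.950 equiv | 0.0500 M |  | the addition at 15 °C, then warmed to 35 °C; the feed brings no volume worth counting | 6.0 h |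
| amber | 0.50 M | 0.950 equiv | 0.0500 M | 35 °C | everything together at the start | 6.0 h |
| violet | 0.50 M | 0.950 equiv (in portions, 3, over 2.5 h) | 0.0500 M | 35 °C | first portion at the start, last at 2.5 h | 6.0 h |
| grey | 0.50 M | 0.950 equiv (fed, over 2.5 h) | 0.0500 M | 35 °C | all else is in the flask from the start; the feed brings no volume worth counting | 6.0 h |
| teal | 0.50 M (fed, over 40 min) | 0.950 equiv | 0.0500 M | 35 °C | all else is in the flask from the start; the feed brings no volume worth counting | 6.0 h |

| run | time / h | trapped intermediate / % | ring / % |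
|---|---|---|---|
| Tuesday's | 0.833 | 1.4 | 1.4 |
| Tuesday's | 1.50 | 3.6 | 2.2 |
| Tuesday's | 2.50 | 5.2 | 3.9 |
| Tuesday's | 3.00 | 7.6 | 6.2 |
| Tuesday's | 4.00 | 7.6 | 4.9 |
| Tuesday's | 5.00 | 8.2 | 9.4 |
| Tuesday's | 6.00 | 9.6 | 9.1 |
| Saturday's | 0.500 | 1.8 | 2.1 |
| Saturday's | 1.00 | 6.2 | 5.1 |
| Saturday's | 1.50 | 4.1 | 2.3 |
| Saturday's | 2.00 | 3.5 | 2.8 |
| Saturday's | 2.50 | 4.0 | 3.5 |
| Saturday's | 3.00 | 5.0 | 0.3 |
| Saturday's | 4.00 | 5.1 | 2.6 |
| Friday's | 0.200 | 0.4 | 0 |
| Friday's | 0.500 | 1.4 | 0.1 |
| Friday's | 1.00 | 2.6 | 1.4 |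
| Friday's | 1.50 | 4.0 | 1.8 |
| Friday's | 2.00 | 4.8 | 2.9 |
| Friday's | 3.00 | 5.2 | 3.1 |
| Friday's | 4.00 | 7.3 | 4.5 |
| Sunday's | 0.667 | 2.1 | 7.1 |
| Sunday's | 1.33 | 4.5 | 11.6 |
| Sunday's | 2.00 | 4.9 | 13.8 |
| Sunday's | 3.00 | 4.1 | 19.4 |
| Sunday's | 4.00 | 3.7 | 21.1 |

(each reading ± 1 percentage point)

- the flask that comes out highest in amount of trapped intermediate, in percent of the substrate charged, or "all alike" when all lie within 1.5 percentage points (green / amber / violet / grey / teal / all alike)
- trapped intermediate at the end, in percent of the substrate charged, green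
- trapped intermediate at the end, in percent of the substrate charged, amber
- trapped intermediate at the end, in percent of the substrate charged, violet
- trapped intermediate at the end, in percent of the substrate charged, grey
- trapped intermediate at the end, in percent of the substrate charged, teal



We assume that one capture agent gives one trapped intermediate. That sets a ceiling C, the capture charge over the substrate charge: 10.0 % in these flasks. Sunday's smaller charge allows 5.00 %, and Sunday's reading at 2.00 h is 4.9 %.

Divide an early slope by its ceiling and we get κ, a pseudo-first-order constant for spending capture agent. Tuesday's reading at 1.50 h gives 0.240 h⁻¹, and Sunday's at 1.33 h gives 0.677 h⁻¹. Interpolated to 35 °C, we read κ as 0.384 h⁻¹.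

Unslowed, amber's starting rate would make 23.0 % by 6.0 h, which is 2.31 ceilings; call this number N. But we take the rate to follow the capture agent left. On that reckoning it ends at 0.0993 of its start, and its mean is 0.390 of the start. A straight average of start and end would give 12.7 %, more than the ceiling, so the curve's own mean is needed. The fill F, the share of the ceiling reached, is one minus e to the minus N: 0.900. We hold κ steady, and that is our assumption, not a reading.

So we expect 9.00 % for amber. Green, counted at the cold κ of 0.0584 h⁻¹ during its addition, has N of 1.49 and gives 7.75 %. That gap of 1.3 percentage points is less than the margin, so we say all alike.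

The forecast differs. It named grey, with grey at 9 %, violet 8.6 %, amber 8 %, teal 8 % and green 7 %, holding that “Feeding activator keeps its level low”.

The flasks come out all alike: amber 8.97 %, teal 8.93 %, grey 8.52 %, violet 8.41 %, green 8.32 %. Green holds 17 % of its capture agent at the end. Read back, that is an N of 1.78, more than our count.

    substrate + activator → activated form (k = 5.32 × 10⁻⁴ M⁻¹ s⁻¹, Ea = 70.0 kJ mol⁻¹)
    activated form → ring (k = 1.08 × 10⁻⁴ s⁻¹, Ea = 108 kJ mol⁻¹)
    substrate + activated form → open dimer (k = 3.85 × 10⁻⁴ M⁻¹ s⁻¹, Ea = 61.0 kJ mol⁻¹)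
    substrate + ring → side product (k = 0.00215 M⁻¹ s⁻¹, Ea = 53.0 kJ mol⁻¹)
    capture agent + activated form → trapped intermediate (k = 0.00140 M⁻¹ s⁻¹, Ea = 78.0 kJ mol⁻¹)
    (constants at 35 °C)

Take teal with 0.085 M of capture agent, other charges held. Its ceiling is 17.0 %, and keeping amber's F, since the feed of 40 min is shorter than the run, gives 15.3 %. The computed flask gives 14.8 %.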